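All runs stem from a simulated flask with made-up constants; the scatter is artificial.

- Reciprocal minutes were my starting unit: a constant k in them says what share of the remaining substrate goes each minute, and if that share holds steady, the fraction of the charge left after time t is exp(−kt).

common to all: initiator 0.50 mM

| run | substrate | reagent | remark | time |
|---|---|---|---|---|
| green | 0.11 M | 0.30 M | run made earlier |  |
| violet | 1.2 M | 0.30 M | run made earlier |  |
| Thursday's | 0.10 M | 0.300 M |  | 12 min |
| Friday's | 0.20 M | 0.300 M |  | 12 min |
| Sunday's | 0.40 M | 0.300 M |  | 12 min |
| Wednesday's | 0.80 M | 0.300 M |  | 12 min |
| Saturday's | 1.5 M | 0.300 M |  | 12 min |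

| run | time / min | target / % | substrate / % |
|---|---|---|---|
| green | 1.00 | 8.3 | 96.2 |
| green | 2.00 | 11.9 | 87.1 |
| green | 3.00 | 17.3 | 82.1 |
| green | 6.00 | 32.9 | 67.2 |
| green | 12.0 | 53.2 | 44.8 |
| violet | 2.50 | 14.3 | 84.9 |
| violet | 5.00 | 23.0 | 76.3 |
| violet | 8.00 | 23.9 | 76.0 |
| violet | 10.0 | 23.5 | 76.3 |
| violet | 12.0 | 23.2 | 77.1 |

(each reading ± 1 percentage point)

- the analysis behind the earlier runs scatters by 1 percentage point, standard deviation
- a reading or a percentage of target counts all its forms, free or not
- the concentration of target that is asked is that of its free form alone
- "hardly changes" means that all values lie within two and a half points (for a concentration: within two and a half percent of the largest)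

- [target] (only what is free in solution) at the end for Thursday's, Friday's, Sunday's, Wednesday's, Saturday's, in this order
- the shape of the row from first to last (falls, then rises / hardly changes / rises all the way / falls all the way / rises, then falls)

- I began with the main step. The last substrate reading of the green run gave k = 0.0669 /min. That k gave 66.9% left at 6.00 min in the green run, against a reading of 67.2%. It also gave 84.6% left at 2.50 min in the violet run, against 84.9%, although the violet charge was ten times the green one. With this step by itself, my reckoning for Wednesday's flask stood at 55.2% of its charge converted by 12 min.

- Next I added the reagent as limiting reagent, taking one reagent per target. For Wednesday's flask this allowed 37.5% of the substrate charge, which is less than 55.2%, so my number dropped to that.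

- Then I added what the violet run showed. It stopped near 23.5% of its charge, a reading worth 0.282 M of target, or 94.0% of the reagent charge. I could not tell where the remainder of the reagent went, so I used this reading as the cap, and my number for Wednesday's flask fell to 35.2%.

- The two limits meet at one charge. The cap over the converted fraction came to 0.511 M, and I called this the turning charge. By this reckoning, with this reagent charge and time, a flask below it converted 55.2% of its charge, and a flask above it converted the cap over its charge. So I reckoned 55.2% for Thursday's, Friday's and Sunday's flasks, and 18.8% for Saturday's. These fractions count free and other forms of target together, as the readings do, so they gave me no split, but I expected the row to bend at the turning charge.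

- The forecast gave 0.053 M, 0.106 M, 0.207 M, 0.272 M and 0.287 M, a row that rises all the way, on the grounds that “The high runs sit at the cap”.

- Free target at 12 min came out at 0.0285 M, 0.0351 M, 0.0484 M, 0.0268 M and 0.0237 M, so the row rises, then falls.

    initiator → 2 initiating radical (k = 3.53 × 10⁻⁵ /s)
    substrate + initiating radical → capped initiator + first chain carrier (k = 3.95 × 10⁶ /M/s)
    reagent + first chain carrier ⇌ target + second chain carrier (K = 0.616, k = 88000 /M/s)
    substrate + second chain carrier → released group + first chain carrier (k = 2.02 × 10⁵ /M/s)
    2 second chain carrier → ended chains (k = 6.00 × 10⁸ /M/s)
    reagent ⇌ dormant form (K = 4.30, k = 3.51 × 10⁻⁴ /s)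
    crystals ⇌ target, rate k7*(cs7 - [target]) while solid is left; crystals form when [target] > cs7 (solubility = 22.0 mM, k = 0.00854 /s)

- Sunday's flask stood highest in free target, with crystals at 42.2% of its charge counted inside target at 54.3%. The row turned at 0.49 M, beside my turning charge of 0.511 M. Saturday's charge of 1.5 M lay above that turning charge, so the cap over the charge gave 18.8%, and that flask held target at 19.4% of its charge with reagent at 0% of its own.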